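**Plan**

- Retrosynthetic cuts, in order: the C3–O acyl bond and the two protecting groups; the three C–H bonds at C4a, C5 and C8a (one hydrogenation); C6–C7 of ring B (6π ring closure); C8a–C8 and C4a–C5 (two cross-couplings on a ring A lactam derivative); C3'–C4' of the side chain (epoxide opening).
- Enabling feature: in ring B, C6 and C7 are unsubstituted methylenes, and the hydrogens on C4a, C5 and C8a all sit on the face of the C3 oxygen, opposite the C2 methyl. Ring B can therefore be closed at C6–C7 with C4a, C5 and C8a still sp2, and the three centres set together by one syn hydrogenation.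
- Forward order: ring A is made first as an alanine-derived N-Boc piperidinone and converted into a bromo enol phosphate; the side-chain alkenyl group is joined at C4a, vinyl at C8a; ring B closes thermally; then hydrogenation, acylation, deprotection.
- Stereochemistry: C2 from L-alanine; C3 by chelation-controlled ketone reduction; C5' from (R)-2-propyloxirane; C4a, C5 and C8a by hydroxyl-directed hydrogenation from the C3-OH face; diene geometry from a Doebner condensation.

Key step: step 13

Assumption: positions carry decahydroquinoline numbers (N1, C2, C3, C4, C4a, C5–C8, C8a; side chain C1'–C8'), compounds 1 and 14 are taken as catalogue items, and the target is isolated as the free base. Abbreviations: Boc = tert-butoxycarbonyl, TBS = tert-butyldimethylsilyl, PMB = 4-methoxybenzyl, Bpin = pinacolatoboryl.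

Step 1
Reactants: 1 tert-butyl [(2S)-1-[methoxy(methyl)amino]-1-oxopropan-2-yl]carbamate (N-Boc-L-alanine N-methoxy-N-methylamide); 2 but-3-en-1-ylmagnesium bromide
Product: 3 tert-butyl [(2S)-3-oxohept-6-en-2-yl]carbamate
Conditions: 2 (3 equiv), THF, −15 → 0 °C; aq. NH4Cl
Reagents that add atoms: none
Why: Weinreb ketone synthesis, in which one equivalent of Grignard reagent removes the carbamate N–H and the next adds once to give a magnesium chelate that releases the ketone only on work-up, so over-addition and erosion of C2 are not expected.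

Step 2
Reactants: 3 tert-butyl [(2S)-3-oxohept-6-en-2-yl]carbamate
Product: 4 tert-butyl [(2S,3R)-3-hydroxyhept-6-en-2-yl]carbamate
Conditions: LiAlH(OtBu)3 (2.5 equiv), EtOH, −78 °C; H2O
Reagents that add atoms: none
Why: Chelation-controlled (cyclic Cram) reduction of an N-H carbamate α-amino ketone, in which hydride should reach the carbonyl from the side of the small C2 hydrogen and so set the new carbinol centre (future C3) as R, anti to nitrogen.

Step 3
Reactants: 4 tert-butyl [(2S,3R)-3-hydroxyhept-6-en-2-yl]carbamate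
Product: 5 tert-butyl [(2S,3R)-3-(tert-butyldimethylsilyloxy)hept-6-en-2-yl]carbamate
Conditions: TBSCl (1.3 equiv), imidazole (2.5 equiv), DMF, rt
Reagents that add atoms: tert-butyldimethylsilyl chloride, CC(C)(C)[Si](C)(C)Cl
Why: Standard silylation of a secondary alcohol under non-basic conditions that avoid cyclic carbamate formation from the neighbouring NHBoc group.

Step 4
Reactants: 5 tert-butyl [(2S,3R)-3-(tert-butyldimethylsilyloxy)hept-6-en-2-yl]carbamate
Product: 8 tert-butyl (2S,3R)-3-(tert-butyldimethylsilyloxy)-6-hydroxy-2-methylpiperidine-1-carboxylate (both C6 epimers), via secondary ozonide 6 (not isolated), via open-chain aldehyde 7 (not isolated)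
Conditions: O3, CH2Cl2, −78 °C; Me2S, −78 °C → rt
Reagents that add atoms: ozone, [O-][O+]=O
Why: Ozonolysis with reductive work-up gives the δ-carbamoyl aldehyde, which should close onto the carbamate N–H to the six-membered N-Boc hemiaminal by ring–chain tautomerism.

Step 5
Reactants: 8 tert-butyl (2S,3R)-3-(tert-butyldimethylsilyloxy)-6-hydroxy-2-methylpiperidine-1-carboxylate
Product: 9 tert-butyl (2S,3R)-3-(tert-butyldimethylsilyloxy)-2-methyl-6-oxopiperidine-1-carboxylate
Conditions: (n-Pr)4N[RuO4] (5 mol %), N-methylmorpholine N-oxide (1.5 equiv), 4 Å MS, CH2Cl2, rt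
Reagents that add atoms: none
Why: Ley oxidation of a cyclic N-acyl hemiaminal to the N-Boc lactam under neutral conditions that leave the silyl ether and the carbamate alone.

Step 6
Reactants: 9 tert-butyl (2S,3R)-3-(tert-butyldimethylsilyloxy)-2-methyl-6-oxopiperidine-1-carboxylate
Product: 11 tert-butyl (2S,3R)-3-(tert-butyldimethylsilyloxy)-6-(diphenoxyphosphoryloxy)-2-methyl-3,4-dihydro-2H-pyridine-1-carboxylate, via potassium enolate 10 (not isolated)
Conditions: KN(SiMe3)2 (1.2 equiv), THF, −78 °C; (PhO)2P(O)Cl (1.2 equiv), −78 °C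
Reagents that add atoms: diphenyl phosphorochloridate, O=P(Cl)(Oc1ccccc1)Oc1ccccc1
Why: O-phosphorylation of the lactam enolate gives the ketene aminal phosphate, the only enolisable position being the ring CH2 next to the carbonyl (future C4a), which has no β-leaving group.

Step 7
Reactants: 11 tert-butyl (2S,3R)-3-(tert-butyldimethylsilyloxy)-6-(diphenoxyphosphoryloxy)-2-methyl-3,4-dihydro-2H-pyridine-1-carboxylate
Product: 13 tert-butyl (2S,3R)-5-bromo-3-(tert-butyldimethylsilyloxy)-6-(diphenoxyphosphoryloxy)-2-methyl-3,4-dihydro-2H-pyridine-1-carboxylate, via dibromide adduct 12 (not isolated)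
Conditions: Br2 (1.05 equiv), CH2Cl2, −78 °C; Et3N (3 equiv), −78 °C → rt
Reagents that add atoms: bromine, BrBr
Why: Bromine addition to the electron-rich ketene aminal alkene followed by amine-induced loss of HBr (addition–elimination, as for enecarbamates) should return the alkene with bromine on its β-carbon, the future C4a.

Step 8
Reactants: 14 (5-chloropent-1-yn-1-yl)trimethylsilane; 15 (R)-2-propyloxirane
Product: 17 (4R)-10-(trimethylsilyl)dec-9-yn-4-ol, via Grignard reagent 16 (not isolated)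
Conditions: 14, Mg, THF, reflux; then CuI (10 mol %), 15, −30 → 0 °C; aq. NH4Cl
Reagents that add atoms: none
Why: Copper-catalysed SN2 opening of a terminal epoxide at its CH2 carbon by an alkyl Grignard reagent forms C3'–C4' without touching the stereocentre, so the R configuration of the epoxide becomes that of C5'.

Step 9
Reactants: 17 (4R)-10-(trimethylsilyl)dec-9-yn-4-ol
Product: 19 1-{[(4R)-dec-9-yn-4-yloxy]methyl}-4-methoxybenzene, via silylalkyne PMB ether 18 (not isolated)
Conditions: NaH (1.5 equiv), 4-MeOC6H4CH2Cl (1.3 equiv), Bu4NI (cat.), DMF, 0 °C → rt; then MeOH, K2CO3, rt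
Reagents that add atoms: 4-methoxybenzyl chloride, COc1ccc(CCl)cc1
Why: Williamson etherification of the secondary alkoxide followed in the same flask by base-mediated methanolysis of the C(sp)–Si bond gives the terminal alkyne with the carbinol protected by a group that later falls with acid.

Step 10
Reactants: 19 1-{[(4R)-dec-9-yn-4-yloxy]methyl}-4-methoxybenzene
Product: 21 2-{(7R)-7-[(4-methoxybenzyl)oxy]dec-1-en-2-yl}-4,4,5,5-tetramethyl-1,3,2-dioxaborolane, via alkenylalane 20 (not isolated)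
Conditions: Ni(dppp)Cl2 (3 mol %), iBu2AlH (1.3 equiv), THF, 0 → 22 °C; then MeOBpin (3 equiv), 0 → 70 °C
Reagents that add atoms: 2-methoxy-4,4,5,5-tetramethyl-1,3,2-dioxaborolane, COB1OC(C)(C)C(C)(C)O1
Why: Nickel-catalysed α-selective (Markovnikov) hydroalumination of a terminal alkyl alkyne places aluminium on the internal carbon, and aluminium-to-boron exchange with the methoxyboronate gives the 1,1-disubstituted alkenylboronate.

Step 11
Reactants: 13 tert-butyl (2S,3R)-5-bromo-3-(tert-butyldimethylsilyloxy)-6-(diphenoxyphosphoryloxy)-2-methyl-3,4-dihydro-2H-pyridine-1-carboxylate; 21 2-{(7R)-7-[(4-methoxybenzyl)oxy]dec-1-en-2-yl}-4,4,5,5-tetramethyl-1,3,2-dioxaborolane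
Product: 22 tert-butyl (2S,3R)-3-(tert-butyldimethylsilyloxy)-6-(diphenoxyphosphoryloxy)-5-{(7R)-7-[(4-methoxybenzyl)oxy]dec-1-en-2-yl}-2-methyl-3,4-dihydro-2H-pyridine-1-carboxylate
Conditions: 21 (1.15 equiv), Pd(dppf)Cl2 (5 mol %), K3PO4 (3 equiv), 1,4-dioxane/H2O (9:1), 60 °C
Reagents that add atoms: none
Why: Suzuki–Miyaura coupling in which zerovalent palladium should insert into the C–Br bond in preference to the much less reactive C–O bond of the enol phosphate, joining the future C4a to the future C5.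

Step 12
Reactants: 22 tert-butyl (2S,3R)-3-(tert-butyldimethylsilyloxy)-6-(diphenoxyphosphoryloxy)-5-{(7R)-7-[(4-methoxybenzyl)oxy]dec-1-en-2-yl}-2-methyl-3,4-dihydro-2H-pyridine-1-carboxylate; 23 tributyl(vinyl)stannane
Product: 24 tert-butyl (2S,3R)-3-(tert-butyldimethylsilyloxy)-6-ethenyl-5-{(7R)-7-[(4-methoxybenzyl)oxy]dec-1-en-2-yl}-2-methyl-3,4-dihydro-2H-pyridine-1-carboxylate
Conditions: 23 (1.5 equiv), Pd(PPh3)4 (5 mol %), LiCl (3 equiv), THF, 60 °C
Reagents that add atoms: none
Why: Chloride-assisted Stille coupling of the nitrogen-activated ketene aminal phosphate installs the vinyl group at the future C8a at a temperature kept below that of ring closure, and any triene that does close early is simply the product of step 13.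

Step 13
Reactants: 24 tert-butyl (2S,3R)-3-(tert-butyldimethylsilyloxy)-6-ethenyl-5-{(7R)-7-[(4-methoxybenzyl)oxy]dec-1-en-2-yl}-2-methyl-3,4-dihydro-2H-pyridine-1-carboxylate
Product: 25 tert-butyl (2S,3R)-3-(tert-butyldimethylsilyloxy)-5-{(5R)-5-[(4-methoxybenzyl)oxy]octyl}-2-methyl-1,2,3,4,6,7-hexahydroquinoline-1-carboxylate (C4a=C5 and C8=C8a)
Conditions: toluene (0.02 M, degassed), 2,6-di-tert-butyl-4-methylphenol (cat.), 110 °C, sealed tube, dark
Reagents that add atoms: none
Why: A concerted thermal 6π-electrocyclisation of the all-carbon triene C7=C8–C8a=C4a–C5=C6 forms the σ-bond C6–C7 and shifts the π-bonds to C8=C8a and C4a=C5. The closest known reaction type is the thermal closure of a (Z)-hexa-1,3,5-triene to a cyclohexa-1,3-diene, here on a 2,3-dialkenyl N-acyl tetrahydropyridine whose central alkene is the enecarbamate bond of ring A and is therefore locked cis. Ring B closes as a six-membered carbocycle in the suprafacial disrotatory mode that is thermally allowed for six electrons. No stereocentre is formed, because both termini (C6 and C7) are unsubstituted CH2 groups, and C2, C3 and C5' are not touched. The step needs ring closure to win over [1,5]-hydrogen shift, dimerisation, oxidation to the aromatic ring and acid-induced loss of the enecarbamate; the ring-enforced s-cis geometry, the unhindered CH2 termini, high dilution, exclusion of air and acid and the moderate temperature should secure this.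

Step 14
Reactants: 25 tert-butyl (2S,3R)-3-(tert-butyldimethylsilyloxy)-5-{(5R)-5-[(4-methoxybenzyl)oxy]octyl}-2-methyl-1,2,3,4,6,7-hexahydroquinoline-1-carboxylate
Product: 26 tert-butyl (2S,3R)-3-hydroxy-5-{(5R)-5-[(4-methoxybenzyl)oxy]octyl}-2-methyl-1,2,3,4,6,7-hexahydroquinoline-1-carboxylate
Conditions: Bu4NF/AcOH (1:1, 3 equiv), THF, 0 → 40 °C
Reagents that add atoms: none
Why: Fluoride cleavage of the secondary silyl ether, buffered with acetic acid so that the freed alkoxide is protonated at once and neither the acid-sensitive dienyl carbamate, the Boc group nor the PMB ether is affected.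

Step 15
Reactants: 26 tert-butyl (2S,3R)-3-hydroxy-5-{(5R)-5-[(4-methoxybenzyl)oxy]octyl}-2-methyl-1,2,3,4,6,7-hexahydroquinoline-1-carboxylate
Product: 27 tert-butyl (2S,3R,4aS,5S,8aR)-3-hydroxy-5-{(5R)-5-[(4-methoxybenzyl)oxy]octyl}-2-methyl-decahydroquinoline-1-carboxylate
Conditions: [Ir(cod)(PCy3)(py)]PF6 (10 mol %), H2 (1 atm), CH2Cl2, 0 °C → rt
Reagents that add atoms: none
Why: Hydroxyl-directed homogeneous hydrogenation, in which the cationic iridium catalyst binds the C3 hydroxyl and should deliver both equivalents of hydrogen to the face that this group occupies, which is also the face opposite the C2 methyl held pseudo-axial by allylic 1,3-strain with N-Boc, so that the hydrogens on C4a, C5 and C8a all arrive cis to the C3 oxygen (4aS,5S,8aR) while the PMB ether is not hydrogenolysed.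

Step 16
Reactants: 28 (E)-hex-2-enal; 29 malonic acid
Product: 31 (2E,4E)-octa-2,4-dienoic acid, via alkylidenemalonic acid 30 (not isolated)
Conditions: pyridine, piperidine (cat.), 90 °C
Reagents that add atoms: none
Why: Doebner modification of the Knoevenagel condensation, in which condensation and decarboxylation in hot pyridine should give the thermodynamically preferred (2E,4E)-dienoic acid.

Step 17
Reactants: 27 tert-butyl (2S,3R,4aS,5S,8aR)-3-hydroxy-5-{(5R)-5-[(4-methoxybenzyl)oxy]octyl}-2-methyl-decahydroquinoline-1-carboxylate; 31 (2E,4E)-octa-2,4-dienoic acid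
Product: 33 tert-butyl (2S,3R,4aS,5S,8aR)-5-{(5R)-5-[(4-methoxybenzyl)oxy]octyl}-2-methyl-3-[(2E,4E)-octa-2,4-dienoyloxy]-decahydroquinoline-1-carboxylate, via mixed anhydride 32 (not isolated)
Conditions: 31 (1.5 equiv), 2,4,6-Cl3C6H2COCl (1.5 equiv), Et3N, THF, rt; then 27, DMAP (2 equiv), toluene, rt → 40 °C
Reagents that add atoms: none
Why: Yamaguchi esterification, in which DMAP attacks the unhindered dienoyl carbonyl of the mixed anhydride and the resulting acylpyridinium acylates the hindered axial C3 hydroxyl, the only free hydroxyl in the molecule.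

Step 18
Reactants: 33 tert-butyl (2S,3R,4aS,5S,8aR)-5-{(5R)-5-[(4-methoxybenzyl)oxy]octyl}-2-methyl-3-[(2E,4E)-octa-2,4-dienoyloxy]-decahydroquinoline-1-carboxylate
Product: 34 lepadin H, (2S,3R,4aS,5S,8aR)-5-[(5R)-5-hydroxyoctyl]-2-methyl-decahydroquinolin-3-yl (2E,4E)-octa-2,4-dienoate
Conditions: CF3CO2H/CH2Cl2 (1:4), anisole (5 equiv), 0 °C → rt; aq. NaHCO3
Reagents that add atoms: none
Why: Acidolysis removes the Boc group and the PMB ether in one operation, anisole trapping the benzylic cation, while the protonated amine and the conjugated dienoate are inert and the bicarbonate wash frees the base.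

**Compound list**

1 | tert-butyl [(2S)-1-[methoxy(methyl)amino]-1-oxopropan-2-yl]carbamate | C[C@H](NC(=O)OC(C)(C)C)C(=O)N(C)OC | starting material
2 | but-3-en-1-ylmagnesium bromide | C=CCC[Mg]Br | starting material
3 | tert-butyl [(2S)-3-oxohept-6-en-2-yl]carbamate | C[C@H](NC(=O)OC(C)(C)C)C(=O)CCC=C | intermediate
4 | tert-butyl [(2S,3R)-3-hydroxyhept-6-en-2-yl]carbamate | C[C@H](NC(=O)OC(C)(C)C)[C@H](O)CCC=C | intermediate
5 | tert-butyl [(2S,3R)-3-(tert-butyldimethylsilyloxy)hept-6-en-2-yl]carbamate | C[C@H](NC(=O)OC(C)(C)C)[C@H](O[Si](C)(C)C(C)(C)C)CCC=C | intermediate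
6 | tert-butyl [(2S,3R)-3-(tert-butyldimethylsilyloxy)-5-(1,2,4-trioxolan-3-yl)pentan-2-yl]carbamate (secondary ozonide) | C[C@H](NC(=O)OC(C)(C)C)[C@H](O[Si](C)(C)C(C)(C)C)CCC1OCOO1 | intermediate
7 | tert-butyl [(2S,3R)-3-(tert-butyldimethylsilyloxy)-6-oxohexan-2-yl]carbamate | C[C@H](NC(=O)OC(C)(C)C)[C@H](O[Si](C)(C)C(C)(C)C)CCC=O | intermediate
8 | tert-butyl (2S,3R)-3-(tert-butyldimethylsilyloxy)-6-hydroxy-2-methylpiperidine-1-carboxylate (C6 epimers) | C[C@H]1[C@H](O[Si](C)(C)C(C)(C)C)CCC(O)N1C(=O)OC(C)(C)C | intermediate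
9 | tert-butyl (2S,3R)-3-(tert-butyldimethylsilyloxy)-2-methyl-6-oxopiperidine-1-carboxylate | C[C@H]1[C@H](O[Si](C)(C)C(C)(C)C)CCC(=O)N1C(=O)OC(C)(C)C | intermediate
10 | potassium enolate of 9 | C[C@H]1[C@H](O[Si](C)(C)C(C)(C)C)CC=C([O-])N1C(=O)OC(C)(C)C.[K+] | intermediate
11 | tert-butyl (2S,3R)-3-(tert-butyldimethylsilyloxy)-6-(diphenoxyphosphoryloxy)-2-methyl-3,4-dihydro-2H-pyridine-1-carboxylate | C[C@H]1[C@H](O[Si](C)(C)C(C)(C)C)CC=C(OP(=O)(Oc2ccccc2)Oc2ccccc2)N1C(=O)OC(C)(C)C | intermediate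
12 | tert-butyl (2S,3R)-5,6-dibromo-3-(tert-butyldimethylsilyloxy)-6-(diphenoxyphosphoryloxy)-2-methylpiperidine-1-carboxylate | C[C@H]1[C@H](O[Si](C)(C)C(C)(C)C)CC(Br)C(Br)(OP(=O)(Oc2ccccc2)Oc2ccccc2)N1C(=O)OC(C)(C)C | intermediate
13 | tert-butyl (2S,3R)-5-bromo-3-(tert-butyldimethylsilyloxy)-6-(diphenoxyphosphoryloxy)-2-methyl-3,4-dihydro-2H-pyridine-1-carboxylate | C[C@H]1[C@H](O[Si](C)(C)C(C)(C)C)CC(Br)=C(OP(=O)(Oc2ccccc2)Oc2ccccc2)N1C(=O)OC(C)(C)C | intermediate
14 | (5-chloropent-1-yn-1-yl)trimethylsilane | C[Si](C)(C)C#CCCCCl | starting material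
15 | (R)-2-propyloxirane | CCC[C@@H]1CO1 | starting material
16 | [5-(trimethylsilyl)pent-4-yn-1-yl]magnesium chloride | C[Si](C)(C)C#CCCC[Mg]Cl | intermediate
17 | (4R)-10-(trimethylsilyl)dec-9-yn-4-ol | CCC[C@@H](O)CCCCC#C[Si](C)(C)C | intermediate
18 | {(7R)-7-[(4-methoxybenzyl)oxy]dec-1-yn-1-yl}trimethylsilane | CCC[C@@H](OCc1ccc(OC)cc1)CCCCC#C[Si](C)(C)C | intermediate
19 | 1-{[(4R)-dec-9-yn-4-yloxy]methyl}-4-methoxybenzene | CCC[C@@H](OCc1ccc(OC)cc1)CCCCC#C | intermediate
20 | diisobutyl{(7R)-7-[(4-methoxybenzyl)oxy]dec-1-en-2-yl}alane | C=C([Al](CC(C)C)CC(C)C)CCCC[C@H](OCc1ccc(OC)cc1)CCC | intermediate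
21 | 2-{(7R)-7-[(4-methoxybenzyl)oxy]dec-1-en-2-yl}-4,4,5,5-tetramethyl-1,3,2-dioxaborolane | C=C(B1OC(C)(C)C(C)(C)O1)CCCC[C@H](OCc1ccc(OC)cc1)CCC | intermediate
22 | tert-butyl (2S,3R)-3-(tert-butyldimethylsilyloxy)-6-(diphenoxyphosphoryloxy)-5-{(7R)-7-[(4-methoxybenzyl)oxy]dec-1-en-2-yl}-2-methyl-3,4-dihydro-2H-pyridine-1-carboxylate | C[C@H]1[C@H](O[Si](C)(C)C(C)(C)C)CC(C(=C)CCCC[C@H](OCc2ccc(OC)cc2)CCC)=C(OP(=O)(Oc2ccccc2)Oc2ccccc2)N1C(=O)OC(C)(C)C | intermediate
23 | tributyl(vinyl)stannane | C=C[Sn](CCCC)(CCCC)CCCC | starting material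
24 | tert-butyl (2S,3R)-3-(tert-butyldimethylsilyloxy)-6-ethenyl-5-{(7R)-7-[(4-methoxybenzyl)oxy]dec-1-en-2-yl}-2-methyl-3,4-dihydro-2H-pyridine-1-carboxylate | C[C@H]1[C@H](O[Si](C)(C)C(C)(C)C)CC(C(=C)CCCC[C@H](OCc2ccc(OC)cc2)CCC)=C(C=C)N1C(=O)OC(C)(C)C | intermediate
25 | tert-butyl (2S,3R)-3-(tert-butyldimethylsilyloxy)-5-{(5R)-5-[(4-methoxybenzyl)oxy]octyl}-2-methyl-1,2,3,4,6,7-hexahydroquinoline-1-carboxylate | C[C@H]1[C@H](O[Si](C)(C)C(C)(C)C)CC2=C(CCCC[C@H](OCc3ccc(OC)cc3)CCC)CCC=C2N1C(=O)OC(C)(C)C | intermediate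
26 | tert-butyl (2S,3R)-3-hydroxy-5-{(5R)-5-[(4-methoxybenzyl)oxy]octyl}-2-methyl-1,2,3,4,6,7-hexahydroquinoline-1-carboxylate | C[C@H]1[C@H](O)CC2=C(CCCC[C@H](OCc3ccc(OC)cc3)CCC)CCC=C2N1C(=O)OC(C)(C)C | intermediate
27 | tert-butyl (2S,3R,4aS,5S,8aR)-3-hydroxy-5-{(5R)-5-[(4-methoxybenzyl)oxy]octyl}-2-methyl-decahydroquinoline-1-carboxylate | C[C@H]1[C@H](O)C[C@H]2[C@@H](CCCC[C@H](OCc3ccc(OC)cc3)CCC)CCC[C@H]2N1C(=O)OC(C)(C)C | intermediate
28 | (E)-hex-2-enal | CCC/C=C/C=O | starting material
29 | malonic acid | OC(=O)CC(=O)O | starting material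
30 | 2-[(E)-hex-2-en-1-ylidene]malonic acid | CCC/C=C/C=C(C(=O)O)C(=O)O | intermediate
31 | (2E,4E)-octa-2,4-dienoic acid | CCC/C=C/C=C/C(=O)O | intermediate
32 | (2E,4E)-octa-2,4-dienoic 2,4,6-trichlorobenzoic anhydride | CCC/C=C/C=C/C(=O)OC(=O)c1c(Cl)cc(Cl)cc1Cl | intermediate
33 | tert-butyl (2S,3R,4aS,5S,8aR)-5-{(5R)-5-[(4-methoxybenzyl)oxy]octyl}-2-methyl-3-[(2E,4E)-octa-2,4-dienoyloxy]-decahydroquinoline-1-carboxylate | CCC/C=C/C=C/C(=O)O[C@@H]1C[C@H]2[C@@H](CCCC[C@H](OCc3ccc(OC)cc3)CCC)CCC[C@H]2N(C(=O)OC(C)(C)C)[C@H]1C | intermediate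
34 | lepadin H | CCC/C=C/C=C/C(=O)O[C@@H]1C[C@H]2[C@@H](CCCC[C@H](O)CCC)CCC[C@H]2N[C@H]1C | target

**Step count and risks**

Total step count: 18. Longest linear sequence: 14 steps (steps 1–7, 11–15, 17 and 18).

Most likely to fail, first: step 15. The conjugated diene may chelate iridium so firmly that turnover stops after partial reduction, or the acidic iridium hydride may isomerise or ionise the dienyl carbamate so that hydrogen no longer arrives on one face throughout. The fallback sets out from 26 and returns at 34. Heterogeneous hydrogenation over Pd/C (H2, EtOAc) should take up the substrate through the face opposite the axial C2 methyl, with the hydroxyl as anchor. It would reduce both alkenes and hydrogenolyse the PMB ether at the same time, giving tert-butyl (2S,3R,4aS,5S,8aR)-3-hydroxy-5-[(5R)-5-hydroxyoctyl]-2-methyl-decahydroquinoline-1-carboxylate F1. The unhindered side-chain hydroxyl is then silylated in preference to the axial, doubly flanked C3 hydroxyl (TBSCl, imidazole, CH2Cl2, 0 °C) to give the C5' mono-silyl ether F2. Yamaguchi esterification with 31 gives the N-Boc C5'-O-silyl dienoate F3, and CF3CO2H/H2O removes silyl ether and Boc together to reach 34.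

Second: step 11. Oxidative addition may fail to discriminate between the C–Br bond and the nitrogen-activated C–O bond of the phosphate, or the tetrasubstituted electron-rich bromide may react so slowly that protodeboronation of 21 takes over. The fallback sets out from 9 and returns at 24; it reverses the order of the couplings and uses a triflate to separate them. Bromination of the lactam enolate (LiN(SiMe3)2, THF, −78 °C; N-bromosuccinimide) gives tert-butyl (2S,3R)-5-bromo-3-(tert-butyldimethylsilyloxy)-2-methyl-6-oxopiperidine-1-carboxylate F4. Enolisation and triflation (KN(SiMe3)2, PhNTf2, THF, −78 °C) give the bromo enol triflate F5. Stille coupling with 23 at room temperature (PdCl2(PPh3)2, LiCl, DMF) should occur only at the triflate and give the 5-bromo-6-ethenyl enecarbamate F6. Suzuki coupling of the remaining bromide with 21 (Pd(dppf)Cl2, K3PO4, dioxane/H2O, 60 °C) then gives 24.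

Third: step 10. Insertion of the nickel hydride may lose its preference for the internal carbon, the terminal C–H may be aluminated instead, or transfer from aluminium to boron may stay incomplete, any of which would contaminate 21 with isomers that are hard to remove. The fallback sets out from 19 and returns at 21. Gold-catalysed Markovnikov hydration (NaAuCl4, MeOH/H2O, reflux) gives (7R)-7-[(4-methoxybenzyl)oxy]decan-2-one F7. Kinetic enolisation on the methyl side and triflation (LiN(iPr)2, THF, −78 °C; PhNTf2) give (7R)-7-[(4-methoxybenzyl)oxy]dec-1-en-2-yl trifluoromethanesulfonate F8. Miyaura borylation (B2pin2, PdCl2(PPh3)2, PPh3, KOPh, toluene, 50 °C) then gives 21.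

**Further compounds**

F1 | step 15 | tert-butyl (2S,3R,4aS,5S,8aR)-3-hydroxy-5-[(5R)-5-hydroxyoctyl]-2-methyl-decahydroquinoline-1-carboxylate | C[C@H]1[C@H](O)C[C@H]2[C@@H](CCCC[C@H](O)CCC)CCC[C@H]2N1C(=O)OC(C)(C)C
F2 | step 15 | tert-butyl (2S,3R,4aS,5S,8aR)-5-[(5R)-5-(tert-butyldimethylsilyloxy)octyl]-3-hydroxy-2-methyl-decahydroquinoline-1-carboxylate | C[C@H]1[C@H](O)C[C@H]2[C@@H](CCCC[C@H](O[Si](C)(C)C(C)(C)C)CCC)CCC[C@H]2N1C(=O)OC(C)(C)C
F3 | step 15 | tert-butyl (2S,3R,4aS,5S,8aR)-5-[(5R)-5-(tert-butyldimethylsilyloxy)octyl]-2-methyl-3-[(2E,4E)-octa-2,4-dienoyloxy]-decahydroquinoline-1-carboxylate | CCC/C=C/C=C/C(=O)O[C@@H]1C[C@H]2[C@@H](CCCC[C@H](O[Si](C)(C)C(C)(C)C)CCC)CCC[C@H]2N(C(=O)OC(C)(C)C)[C@H]1C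
F4 | step 11 | tert-butyl (2S,3R)-5-bromo-3-(tert-butyldimethylsilyloxy)-2-methyl-6-oxopiperidine-1-carboxylate (C5 epimers) | C[C@H]1[C@H](O[Si](C)(C)C(C)(C)C)CC(Br)C(=O)N1C(=O)OC(C)(C)C
F5 | step 11 | tert-butyl (2S,3R)-5-bromo-3-(tert-butyldimethylsilyloxy)-2-methyl-6-(trifluoromethylsulfonyloxy)-3,4-dihydro-2H-pyridine-1-carboxylate | C[C@H]1[C@H](O[Si](C)(C)C(C)(C)C)CC(Br)=C(OS(=O)(=O)C(F)(F)F)N1C(=O)OC(C)(C)C
F6 | step 11 | tert-butyl (2S,3R)-5-bromo-3-(tert-butyldimethylsilyloxy)-6-ethenyl-2-methyl-3,4-dihydro-2H-pyridine-1-carboxylate | C[C@H]1[C@H](O[Si](C)(C)C(C)(C)C)CC(Br)=C(C=C)N1C(=O)OC(C)(C)C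
F7 | step 10 | (7R)-7-[(4-methoxybenzyl)oxy]decan-2-one | CC(=O)CCCC[C@H](OCc1ccc(OC)cc1)CCC
F8 | step 10 | (7R)-7-[(4-methoxybenzyl)oxy]dec-1-en-2-yl trifluoromethanesulfonate | C=C(OS(=O)(=O)C(F)(F)F)CCCC[C@H](OCc1ccc(OC)cc1)CCC
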